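The oxolane ring (O1, C2–C5) is read as a γ-lactone with C5 at the carboxyl level. C4 and C3 then become the α- and β-carbons of a flat 5-aryl-2(5H)-furanone whose only stereocentre, aryl-bearing C2, shields one face. In one flask a vinyl cuprate delivers the latent C9 to C3 opposite the C2 aryl ring. The resulting enolate is benzylated at C4, making C3–C9 and C4–C7' and uniting three fragments. The precursor is the (S)-butenolide carrying an O-benzylguaiacyl group, obtained by ring-closing metathesis. C4 is redefined afterwards by enolate hydroxylation, and the lactone is reduced to the ether before the vinyl group is cleaved.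

Key step: step 8

Remark on numbering: C2–C5, C9 and C7' in the text are the locants of the target oxolane (O1, C2 aryl, C3 bearing C9, C4 bearing OH and the C7' methylene, C5). The target is (2S,3R,4S), with the C2 aryl group and C4–OH on one face and C9 and C7' on the other. Systematic names carry their own locants.

Step 1
Reactants: 1 vanillin
Product: 2 4-(benzyloxy)-3-methoxybenzaldehyde
Conditions: BnBr, K2CO3, DMF, 60 °C
Reagents that add atoms: benzyl bromide, BrCc1ccccc1
Why: Williamson ether synthesis on the acidic phenol, giving a benzyl ether that tolerates the Grignard, cuprate, amide base, hydride and cold Lewis acid steps ahead and leaves by hydrogenolysis at the end.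

Step 2
Reactants: 2 4-(benzyloxy)-3-methoxybenzaldehyde; 3 vinylmagnesium bromide
Product: 4 rac-1-[4-(benzyloxy)-3-methoxyphenyl]prop-2-en-1-ol
Conditions: THF, −78 to 0 °C; aq. NH4Cl
Reagents that add atoms: none
Why: Grignard 1,2-addition to a non-enolisable aromatic aldehyde, which creates the future C2 carbinol centre as a racemate that step 3 resolves.

Step 3
Reactants: 4 rac-1-[4-(benzyloxy)-3-methoxyphenyl]prop-2-en-1-ol
Product: 5 (1S)-1-[4-(benzyloxy)-3-methoxyphenyl]prop-2-en-1-ol
Conditions: immobilised Candida antarctica lipase B (Novozym 435), vinyl acetate, MTBE, 30 °C, stopped just past half conversion; chromatography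
Reagents that add atoms: none
Why: Lipase-catalysed kinetic resolution by irreversible transesterification, in which the Kazlauskas rule (aryl as large group, vinyl as medium group) predicts acetylation of the R alcohol, so that running slightly beyond half conversion should leave the S alcohol, the source of C2, in high enantiomeric purity.

Step 4
Reactants: 5 (1S)-1-[4-(benzyloxy)-3-methoxyphenyl]prop-2-en-1-ol; 6 acryloyl chloride
Product: 7 (1S)-1-[4-(benzyloxy)-3-methoxyphenyl]prop-2-en-1-yl prop-2-enoate
Conditions: iPr2NEt, CH2Cl2, −20 to 0 °C; chromatography on Et3N-washed silica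
Reagents that add atoms: none
Why: O-acylation of an alcohol by an acid chloride under basic conditions leaves the carbinol C–O bond untouched, so the S configuration is retained, and cold acid-free handling avoids ionisation of the electron-rich benzylic allylic ester.

Step 5
Reactants: 7 (1S)-1-[4-(benzyloxy)-3-methoxyphenyl]prop-2-en-1-yl prop-2-enoate
Product: 8 (5S)-5-[4-(benzyloxy)-3-methoxyphenyl]furan-2(5H)-one
Conditions: second-generation Grubbs catalyst RuCl2(=CHPh)(PCy3)(SIMes) (5 mol%), CH2Cl2 (0.01 M), reflux; silica filtration, recrystallisation, no amine base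
Reagents that add atoms: none
Why: Ring-closing metathesis of an allyl acrylate to a butenolide with loss of ethene is a standard use of this carbene-ligated ruthenium catalyst, and its neutral conditions leave the base-sensitive C2–H and hence the stereocentre untouched, while recrystallisation can raise the enantiomeric purity further.

Step 6
Reactants: 2 4-(benzyloxy)-3-methoxybenzaldehyde
Product: 9 [4-(benzyloxy)-3-methoxyphenyl]methanol
Conditions: NaBH4, MeOH, 0 °C
Reagents that add atoms: none
Why: Borohydride reduction of an aromatic aldehyde to the benzylic alcohol, with no competing functionality.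

Step 7
Reactants: 9 [4-(benzyloxy)-3-methoxyphenyl]methanol
Product: 10 1-(benzyloxy)-4-(bromomethyl)-2-methoxybenzene
Conditions: PBr3 (0.4 equiv), Et2O, 0 °C
Reagents that add atoms: phosphorus tribromide, BrP(Br)Br
Why: Bromination of a primary benzylic alcohol through its phosphite ester and SN2 attack of bromide, the crystalline bromide being used soon after preparation because electron-rich benzylic bromides keep poorly.

Step 8
Reactants: 8 (5S)-5-[4-(benzyloxy)-3-methoxyphenyl]furan-2(5H)-one; 3 vinylmagnesium bromide; 10 1-(benzyloxy)-4-(bromomethyl)-2-methoxybenzene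
Product: 13 (3S,4S,5S)-5-[4-(benzyloxy)-3-methoxyphenyl]-3-{[4-(benzyloxy)-3-methoxyphenyl]methyl}-4-ethenyloxolan-2-one (all-trans lactone), via bromomagnesium divinylcuprate 11 (not isolated), via bromomagnesium lactone enolate 12 (not isolated)
Conditions: 3 (2.6 equiv), CuBr·SMe2 (1.3 equiv), THF/Me2S, −78 to −40 °C; 8 added slowly at −78 °C; then DMPU, 10 (2.5 equiv), −78 to 0 °C; aq. NH4Cl/NH3
Reagents that add atoms: none
Why: Divinylcuprate 11 binds the C3=C4 double bond of 8 as a π-complex, adds oxidatively at C3 to a trivalent-copper β-cuprio enolate and reductively eliminates to forge C3–C9, leaving magnesium enolate 12, whose C4 then displaces bromide from 10 in an SN2 reaction to forge C4–C7'. The closest known reaction type is the tandem cuprate conjugate addition–enolate alkylation (three-component coupling) of cyclic enones and butenolides, and no ring is closed because the lactone ring is carried through intact. C3 is controlled by the C2 aryl ring, the only substituent on the planar furanone, which screens its own face so that the vinyl group arrives anti to it (2,3-trans). C4 is controlled by the newly installed vinyl group, the bromide approaching the opposite enolate face (3,4-trans), but this centre is flattened again in step 9, so its selectivity does not matter. The step needs 1,4- rather than 1,2-addition and addition rather than removal of the acidic benzylic C2–H, which would racemise 8 through its aromatic 2-oxidofuran; the soft and weakly basic cuprate at −78 °C and slow addition of 8 to an excess of 11, so that free butenolide never coexists with enolate, secure both. C-alkylation and monoalkylation are secured by the highly reactive benzylic bromide, the DMPU cosolvent that loosens the magnesium enolate, and the crowding at C4 that disfavours a second alkylation.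

Step 9
Reactants: 13 all-trans lactone
Product: 15 (3S,4R,5S)-5-[4-(benzyloxy)-3-methoxyphenyl]-3-{[4-(benzyloxy)-3-methoxyphenyl]methyl}-4-ethenyl-3-hydroxyoxolan-2-one, via potassium lactone enolate 14 (not isolated)
Conditions: KN(SiMe3)2 (1.3 equiv), THF, −78 °C; then 2-(benzenesulfonyl)-3-phenyloxaziridine (1.5 equiv), −78 °C; AcOH
Reagents that add atoms: 2-(benzenesulfonyl)-3-phenyloxaziridine, O=S(=O)(c1ccccc1)N1OC1c1ccccc1
Why: Davis oxidation of a lactone enolate, in which planar enolate 14 should accept oxygen on the face anti to the adjacent C3 vinyl group, as is usual for β-substituted butyrolactone enolates where the neighbouring group outweighs the remote γ-aryl group, so that C4–OH ends up trans and the C7' arylmethyl group cis to the vinyl group (4S of the target).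

Step 10
Reactants: 15 α-hydroxy lactone
Product: 16 (3S,4R,5S)-5-[4-(benzyloxy)-3-methoxyphenyl]-3-{[4-(benzyloxy)-3-methoxyphenyl]methyl}-4-ethenyloxolane-2,3-diol (lactol, anomers)
Conditions: iBu2AlH (2.5 equiv), CH2Cl2, −78 °C; aq. potassium sodium tartrate
Reagents that add atoms: none
Why: Partial reduction of a lactone with diisobutylaluminium hydride, where the first equivalent is consumed by the tertiary hydroxyl and the tetrahedral aluminium hemiacetal is stable at −78 °C, so that reduction stops at the lactol and the vinyl group and benzyl ethers are untouched.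

Step 11
Reactants: 16 lactol
Product: 18 (3S,4R,5S)-5-[4-(benzyloxy)-3-methoxyphenyl]-3-{[4-(benzyloxy)-3-methoxyphenyl]methyl}-4-ethenyloxolan-3-ol, via cyclic oxocarbenium ion 17 (not isolated)
Conditions: Et3SiH (5 equiv), BF3·OEt2 (2 equiv), CH2Cl2, −78 to −40 °C; cold aq. NaHCO3
Reagents that add atoms: none
Why: Ionic hydrogenation of a lactol, in which BF3 ionises the anomeric C5–OH much faster than the C2–O benzylic ether at low temperature and the large excess of silane delivers hydride to oxocarbenium ion 17 at C5, which becomes a CH2 group, so that no stereocentre is made or disturbed.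

Step 12
Reactants: 18 vinyl oxolanol
Product: 21 (3S,4R,5S)-5-[4-(benzyloxy)-3-methoxyphenyl]-3-{[4-(benzyloxy)-3-methoxyphenyl]methyl}-4-(hydroxymethyl)oxolan-3-ol (4,4'-di-O-benzylolivil), via vicinal diol 19 (not isolated), via C9 aldehyde 20 (not isolated)
Conditions: OsO4 (2 mol%), NaIO4 (4 equiv), 2,6-lutidine (2 equiv), 1,4-dioxane/H2O, rt; brief extraction; then NaBH4, MeOH, 0 °C
Reagents that add atoms: osmium tetroxide, O=[Os](=O)(=O)=O; sodium periodate, [Na+].[O-]I(=O)(=O)=O
Why: Lemieux–Johnson oxidation (catalytic osmylation to diol 19 and periodate glycol cleavage to aldehyde 20) followed by borohydride reduction trims the vinyl group to the C9 hydroxymethyl group without touching the electron-rich arenes that ozone might attack, the lutidine buffer and immediate reduction protect the epimerisable C3 of the β-hydroxy aldehyde, and because C5 is already an ether the new primary alcohol cannot translactonise and the aldehyde has no carboxylate leaving group at C2.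

Step 13
Reactants: 21 4,4'-di-O-benzylolivil
Product: 22 [(2S,3R,4S)-2-[4-(benzyloxy)-3-methoxyphenyl]-4-{[4-(benzyloxy)-3-methoxyphenyl]methyl}-4-hydroxyoxolan-3-yl]methyl acetate
Conditions: Ac2O (1.2 equiv), pyridine, CH2Cl2, 0 °C to rt
Reagents that add atoms: acetic anhydride, CC(=O)OC(C)=O
Why: Chemoselective acetylation of the primary C9 alcohol, since without an acyl-transfer catalyst the crowded tertiary C4–OH is inert and its trans placement to C9 also disfavours later acetyl migration.

Step 14
Reactants: 22 di-O-benzyl monoacetate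
Product: 23 olivil monoacetate, [(2S,3R,4S)-4-hydroxy-2-(4-hydroxy-3-methoxyphenyl)-4-[(4-hydroxy-3-methoxyphenyl)methyl]oxolan-3-yl]methyl acetate
Conditions: H2 (1 atm), 10% Pd/C, EtOAc, rt, stopped after uptake of two equivalents
Reagents that add atoms: none
Why: Catalytic hydrogenolysis of the two aryl benzyl ethers, which in neutral ethyl acetate at atmospheric pressure is much faster than cleavage of the hindered cyclic C2–O benzylic ether, while the acetate and the tertiary alcohol are inert.

Compound list
1 | vanillin | COc1cc(C=O)ccc1O | starting material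
2 | 4-(benzyloxy)-3-methoxybenzaldehyde | COc1cc(C=O)ccc1OCc1ccccc1 | intermediate
3 | vinylmagnesium bromide | C=C[Mg]Br | starting material
4 | rac-1-[4-(benzyloxy)-3-methoxyphenyl]prop-2-en-1-ol | C=CC(O)c1ccc(OCc2ccccc2)c(OC)c1 | intermediate
5 | (1S)-1-[4-(benzyloxy)-3-methoxyphenyl]prop-2-en-1-ol | C=C[C@H](O)c1ccc(OCc2ccccc2)c(OC)c1 | intermediate
6 | acryloyl chloride | C=CC(=O)Cl | starting material
7 | (1S)-1-[4-(benzyloxy)-3-methoxyphenyl]prop-2-en-1-yl prop-2-enoate | C=CC(=O)O[C@H](c1ccc(OCc2ccccc2)c(OC)c1)C=C | intermediate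
8 | (5S)-5-[4-(benzyloxy)-3-methoxyphenyl]furan-2(5H)-one | O=C1O[C@H](c2ccc(OCc3ccccc3)c(OC)c2)C=C1 | intermediate
9 | [4-(benzyloxy)-3-methoxyphenyl]methanol | COc1cc(CO)ccc1OCc1ccccc1 | intermediate
10 | 1-(benzyloxy)-4-(bromomethyl)-2-methoxybenzene | COc1cc(CBr)ccc1OCc1ccccc1 | intermediate
11 | bromomagnesium divinylcuprate | C=C[Cu-]C=C.[Mg+]Br | intermediate
12 | bromomagnesium (4S,5S)-5-[4-(benzyloxy)-3-methoxyphenyl]-4-ethenyl-4,5-dihydrofuran-2-olate | C1=C(O[Mg]Br)O[C@H](c2ccc(OCc3ccccc3)c(OC)c2)[C@H]1C=C | intermediate
13 | (3S,4S,5S)-5-[4-(benzyloxy)-3-methoxyphenyl]-3-{[4-(benzyloxy)-3-methoxyphenyl]methyl}-4-ethenyloxolan-2-one | COc1cc(C[C@@H]2C(=O)O[C@H](c3ccc(OCc4ccccc4)c(OC)c3)[C@H]2C=C)ccc1OCc1ccccc1 | intermediate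
14 | potassium (4S,5S)-5-[4-(benzyloxy)-3-methoxyphenyl]-3-{[4-(benzyloxy)-3-methoxyphenyl]methyl}-4-ethenyl-4,5-dihydrofuran-2-olate | COc1cc(CC2=C([O-])O[C@H](c3ccc(OCc4ccccc4)c(OC)c3)[C@H]2C=C)ccc1OCc1ccccc1.[K+] | intermediate
15 | (3S,4R,5S)-5-[4-(benzyloxy)-3-methoxyphenyl]-3-{[4-(benzyloxy)-3-methoxyphenyl]methyl}-4-ethenyl-3-hydroxyoxolan-2-one | COc1cc(C[C@@]2(O)C(=O)O[C@H](c3ccc(OCc4ccccc4)c(OC)c3)[C@H]2C=C)ccc1OCc1ccccc1 | intermediate
16 | (3S,4R,5S)-5-[4-(benzyloxy)-3-methoxyphenyl]-3-{[4-(benzyloxy)-3-methoxyphenyl]methyl}-4-ethenyloxolane-2,3-diol, anomeric mixture | COc1cc(C[C@@]2(O)C(O)O[C@H](c3ccc(OCc4ccccc4)c(OC)c3)[C@H]2C=C)ccc1OCc1ccccc1 | intermediate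
17 | C5=O1 oxocarbenium ion derived from 16, ring stereocentres unchanged | COc1cc(C[C@@]2(O)C=[O+][C@H](c3ccc(OCc4ccccc4)c(OC)c3)[C@H]2C=C)ccc1OCc1ccccc1 | intermediate
18 | (3S,4R,5S)-5-[4-(benzyloxy)-3-methoxyphenyl]-3-{[4-(benzyloxy)-3-methoxyphenyl]methyl}-4-ethenyloxolan-3-ol | COc1cc(C[C@@]2(O)CO[C@H](c3ccc(OCc4ccccc4)c(OC)c3)[C@H]2C=C)ccc1OCc1ccccc1 | intermediate
19 | 4-(1,2-dihydroxyethyl) analogue of 18, ring stereocentres as in 18, epimers at the new carbinol carbon | COc1cc(C[C@@]2(O)CO[C@H](c3ccc(OCc4ccccc4)c(OC)c3)[C@H]2C(O)CO)ccc1OCc1ccccc1 | intermediate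
20 | (2S,3R,4S)-2-[4-(benzyloxy)-3-methoxyphenyl]-4-{[4-(benzyloxy)-3-methoxyphenyl]methyl}-4-hydroxyoxolane-3-carbaldehyde | COc1cc(C[C@@]2(O)CO[C@H](c3ccc(OCc4ccccc4)c(OC)c3)[C@H]2C=O)ccc1OCc1ccccc1 | intermediate
21 | (3S,4R,5S)-5-[4-(benzyloxy)-3-methoxyphenyl]-3-{[4-(benzyloxy)-3-methoxyphenyl]methyl}-4-(hydroxymethyl)oxolan-3-ol | COc1cc(C[C@@]2(O)CO[C@H](c3ccc(OCc4ccccc4)c(OC)c3)[C@H]2CO)ccc1OCc1ccccc1 | intermediate
22 | [(2S,3R,4S)-2-[4-(benzyloxy)-3-methoxyphenyl]-4-{[4-(benzyloxy)-3-methoxyphenyl]methyl}-4-hydroxyoxolan-3-yl]methyl acetate | COc1cc(C[C@@]2(O)CO[C@H](c3ccc(OCc4ccccc4)c(OC)c3)[C@H]2COC(C)=O)ccc1OCc1ccccc1 | intermediate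
23 | olivil monoacetate | COc1cc(C[C@@]2(O)CO[C@H](c3ccc(O)c(OC)c3)[C@H]2COC(C)=O)ccc1O | target

Total step count: 14. Longest linear sequence: 12 steps (steps 1–5 and 8–14). Steps 6 and 7 form the short branch to the bromide from the shared intermediate 2.

Steps most likely to fail

Step 8. The mixed magnesium/copper enolate may alkylate sluggishly. Proton exchange between enolate and product, consumption of the bromide by leftover vinylcopper species, or racemisation of unreacted butenolide could then erode the one-flask coupling. The fallback makes the same two bonds in two flasks and sets out from 8. The cuprate addition is run as before, but enolate 12 is protonated at −78 °C with aq. NH4Cl to give the trans β-vinyl lactone (4R,5S)-5-[4-(benzyloxy)-3-methoxyphenyl]-4-ethenyloxolan-2-one F1, which is purified free of copper salts. Deprotonation with LiN(SiMe3)2 in THF at −78 °C gives the clean lithium enolate F2. This is alkylated with 10 anti to the vinyl group, and the route is rejoined at 13.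

Step 9. Facial selectivity of the oxygen transfer to the tetrasubstituted enolate may be poor, or the enolate may be captured by the sulfonimine formed from the oxaziridine. The fallback replaces the anionic oxidation by epoxidation of a neutral, isolated ketene acetal and sets out from 13. Enolate 14 is generated as before and silylated with Me3SiCl to the trimethylsilyl ketene acetal F3, which is freed from salts by filtration under argon. Rubottom oxidation with mCPBA (NaHCO3 buffer, hexane/CH2Cl2, −20 °C) should attack the electron-rich C4=C5 bond far faster than the vinyl group. Attack is again expected anti to that group, and silyl migration then gives the α-trimethylsilyloxy lactone F4. Citric acid in MeOH removes the silyl group, and the route is rejoined at 15.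

Step 11. The Lewis acid may ionise the C2–O bond next to the electron-rich aryl ring. That would open the way to C2 epimerisation, reductive ring opening, or Friedel–Crafts closure of the C7' arene onto C2. The fallback avoids acid altogether and sets out from 15, bypassing 16. LiAlH4 in THF at 0 °C gives (2S,3R,4S)-4-[4-(benzyloxy)-3-methoxyphenyl]-2-{[4-(benzyloxy)-3-methoxyphenyl]methyl}-3-ethenylbutane-1,2,4-triol F5. TsCl (1.1 equiv) in pyridine at 0 °C sulfonylates the only primary hydroxyl to the 1-O-tosylate F6. On warming in pyridine this is displaced by the C2 hydroxyl in a 5-exo-tet etherification at C5. The C2–O bond is never broken, so C2 keeps its configuration, and the route is rejoined at 18.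

Further compounds
F1 | step 8 | (4R,5S)-5-[4-(benzyloxy)-3-methoxyphenyl]-4-ethenyloxolan-2-one | C1C(=O)O[C@H](c2ccc(OCc3ccccc3)c(OC)c2)[C@H]1C=C
F2 | step 8 | lithium (4S,5S)-5-[4-(benzyloxy)-3-methoxyphenyl]-4-ethenyl-4,5-dihydrofuran-2-olate | C1=C(O[Li])O[C@H](c2ccc(OCc3ccccc3)c(OC)c2)[C@H]1C=C
F3 | step 9 | trimethylsilyl ketene acetal of 13 | COc1cc(CC2=C(O[Si](C)(C)C)O[C@H](c3ccc(OCc4ccccc4)c(OC)c3)[C@H]2C=C)ccc1OCc1ccccc1
F4 | step 9 | O-trimethylsilyl ether of 15 | COc1cc(C[C@@]2(O[Si](C)(C)C)C(=O)O[C@H](c3ccc(OCc4ccccc4)c(OC)c3)[C@H]2C=C)ccc1OCc1ccccc1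
F5 | step 11 | (2S,3R,4S)-4-[4-(benzyloxy)-3-methoxyphenyl]-2-{[4-(benzyloxy)-3-methoxyphenyl]methyl}-3-ethenylbutane-1,2,4-triol | COc1cc(C[C@@](O)(CO)[C@H](C=C)[C@H](O)c2ccc(OCc3ccccc3)c(OC)c2)ccc1OCc1ccccc1
F6 | step 11 | 1-O-(4-methylbenzenesulfonyl) derivative of F5 | COc1cc(C[C@@](O)(COS(=O)(=O)c2ccc(C)cc2)[C@H](C=C)[C@H](O)c2ccc(OCc3ccccc3)c(OC)c2)ccc1OCc1ccccc1
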